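The target is a 2,3-epoxy-2-methylcyclohexanone; in 7-oxabicyclo[4.1.0]heptan-2-one numbering C1 is the methyl-bearing epoxide carbon, C2 the ketone, C3 the tiglate carbon, C4 carries the dienone arm, C5 is CH2 and C6 the epoxide CH. Everything rests on a one-flask anionic [3+3] annulation that forms C4–C5 and C1–C2: the trianion of a malic-acid-derived δ-hydroxy β-keto diester is allylated at its γ-carbon by (Z)-1-bromo-3-iodobut-2-ene, and iodine–lithium exchange then closes the ring onto the methyl ester. The step exploits that C4 lies between the oxygen-bearing C3 and a ketone-to-be, and that C1–C6 is a masked Z-alkene. The precursor is acyclic and already holds the C3 stereocentre.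

Key step: step 5

Remark: the acetonide acid 4 of (S)-malic acid is taken as a commercial compound; ring locants in the text are those of 7-oxabicyclo[4.1.0]heptan-2-one.

Step 1
Reactants: 1 but-2-yn-1-ol
Product: 2 (Z)-3-iodobut-2-en-1-ol
Conditions: NaAlH2(OCH2CH2OCH3)2, THF, 0 °C to rt; then I2, −78 °C to 0 °C
Reagents that add atoms: iodine, II
Why: Hydroxyl-directed trans-hydroalumination of the propargylic alcohol places aluminium on C3 cis to the CH2O group, and iodinolysis with retention should give the Z vinyl iodide (hydroalumination–iodination).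

Step 2
Reactants: 2 (Z)-3-iodobut-2-en-1-ol
Product: 3 (Z)-1-bromo-3-iodobut-2-ene
Conditions: CBr4, PPh3, CH2Cl2, 0 °C
Reagents that add atoms: carbon tetrabromide, BrC(Br)(Br)Br
Why: The Appel reaction converts the primary allylic alcohol into the bromide without touching the vinyl iodide or the alkene geometry.

Step 3
Reactants: 4 2-[(4S)-2,2-dimethyl-5-oxo-1,3-dioxolan-4-yl]acetic acid
Product: 6 prop-2-en-1-yl 4-[(4S)-2,2-dimethyl-5-oxo-1,3-dioxolan-4-yl]-3-oxobutanoate, via acyl Meldrum's acid 5 (not isolated)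
Conditions: Meldrum's acid, DCC, DMAP, CH2Cl2, 0 °C to rt; then allyl alcohol, toluene, 80 °C
Reagents that add atoms: Meldrum's acid (2,2-dimethyl-1,3-dioxane-4,6-dione), CC1(C)OC(=O)CC(=O)O1; allyl alcohol, C=CCO
Why: C-Acylation of Meldrum's acid by the carbodiimide-activated acid and alcoholysis of the acyl Meldrum's acid with loss of acetone and CO2 is the standard two-carbon homologation of an acid to a β-keto ester, and the dioxolanone stereocentre is a spectator.

Step 4
Reactants: 6 prop-2-en-1-yl 4-[(4S)-2,2-dimethyl-5-oxo-1,3-dioxolan-4-yl]-3-oxobutanoate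
Product: 7 6-methyl 1-prop-2-en-1-yl (5S)-5-hydroxy-3-oxohexanedioate
Conditions: MeOH, p-TsOH (cat.), rt
Reagents that add atoms: methanol, CO
Why: Acid-catalysed transesterification opens the activated dioxolanone to the methyl α-hydroxy ester and acetone without involving the stereocentre.

Step 5
Reactants: 7 6-methyl 1-prop-2-en-1-yl (5S)-5-hydroxy-3-oxohexanedioate; 3 (Z)-1-bromo-3-iodobut-2-ene
Product: 9 prop-2-en-1-yl 3-[(1R,2S)-2-hydroxy-4-methyl-3-oxocyclohex-4-en-1-yl]-3-oxopropanoate, via γ-allylated keto diester 8 (not isolated)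
Conditions: NaH (2.0 equiv), THF, 0 °C; LDA (1.05 equiv), −78 °C; 3, −78 to −30 °C; t-BuLi (3.2 equiv), −78 °C; AcOH
Reagents that add atoms: none
Why: NaH and LDA turn 7 into its trianion (alkoxide, β-keto ester enolate, γ-carbanion), which the allylic bromide of 3 should alkylate only at the γ-carbon to give 8 (ring bond C4–C5), the reaction type of β-keto ester dianion alkylation and of the Fráter–Seebach alkylation of β-oxido enolates. t-BuLi, whose first equivalent returns the liberated diisopropylamine to LDA, then exchanges iodine for lithium, and the alkenyllithium adds to the neighbouring methyl ester and expels methoxide (ring bond C1–C2), a Parham-type cyclisation. The ring closes by a 6-exo-trig acyl substitution that leaves the Z-alkene inside the ring. The new stereocentre (C4 of the core) is set in the alkylation, where the lithium-chelated oxido enolate is attacked anti to the ester-bearing carbinol substituent, so that hydroxyl and keto ester arm should end trans; the carbinol centre comes from 4 and its alkoxide shields it from enolisation and from β-elimination. Three selectivities are needed: γ-C-alkylation (secured by the reactivity order of the polyanion), ring closure onto the methyl ester and not the keto ester (secured because the keto ester sits as an unreactive enolate, leaving one electrophile), and a vinyl metal cis to the allylic carbon (secured by the Z iodide from step 1).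

Step 6
Reactants: 9 prop-2-en-1-yl 3-[(1R,2S)-2-hydroxy-4-methyl-3-oxocyclohex-4-en-1-yl]-3-oxopropanoate
Product: 10 (5R,6S)-5-acetyl-6-hydroxy-2-methylcyclohex-2-en-1-one
Conditions: Pd(PPh3)4 (cat.), HCO2H, Et3N, THF, rt
Reagents that add atoms: none
Why: In this Tsuji–Trost deallylation zerovalent palladium ionises the allyl ester, formate reduces the allyl complex to propene and the β-keto acid decarboxylates under nearly neutral conditions that should leave both stereocentres untouched.

Step 7
Reactants: 10 (5R,6S)-5-acetyl-6-hydroxy-2-methylcyclohex-2-en-1-one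
Product: 11 1-[(1R,2S)-2-hydroxy-4-methyl-3-oxocyclohex-4-en-1-yl]ethenyl trifluoromethanesulfonate
Conditions: KN(SiMe3)2 (2.1 equiv), THF, −78 °C; PhNTf2, −78 to −40 °C
Reagents that add atoms: N-phenylbis(trifluoromethanesulfonimide), O=S(=O)(N(c1ccccc1)S(=O)(=O)C(F)(F)F)C(F)(F)F
Why: The first equivalent of base forms the alkoxide, which shields the adjacent ring C–H, so the second should remove the least hindered acetyl CH3 proton and the kinetic enolate is O-sulfonylated (enol triflate formation).

Step 8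
Reactants: 11 1-[(1R,2S)-2-hydroxy-4-methyl-3-oxocyclohex-4-en-1-yl]ethenyl trifluoromethanesulfonate
Product: 12 (1S,6R)-3-methyl-2-oxo-6-{1-[(trifluoromethanesulfonyl)oxy]ethenyl}cyclohex-3-en-1-yl (2E)-2-methylbut-2-enoate
Conditions: (E)-2-methylbut-2-enoyl chloride, pyridine, DMAP (cat.), CH2Cl2, 0 °C
Reagents that add atoms: (E)-2-methylbut-2-enoyl chloride, C/C=C(\C)C(=O)Cl
Why: DMAP-catalysed acylation of the secondary α-hydroxy ketone installs the tiglate, and because the neighbouring ring C–H is no longer acidified after step 7, β-elimination of the new ester is not expected.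

Step 9
Reactants: 12 (1S,6R)-3-methyl-2-oxo-6-{1-[(trifluoromethanesulfonyl)oxy]ethenyl}cyclohex-3-en-1-yl (2E)-2-methylbut-2-enoate
Product: 13 (1S,2S,6R)-2-hydroxy-3-methyl-6-{1-[(trifluoromethanesulfonyl)oxy]ethenyl}cyclohex-3-en-1-yl (2E)-2-methylbut-2-enoate
Conditions: NaBH4, CeCl3·7H2O, MeOH, −78 °C
Reagents that add atoms: none
Why: In the Luche 1,2-reduction axial hydride attack on the half-chair enone should give the pseudo-equatorial alcohol, trans to the tiglate and cis to the enol triflate arm, while tiglate and enol triflate are inert.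

Step 10
Reactants: 13 (1S,2S,6R)-2-hydroxy-3-methyl-6-{1-[(trifluoromethanesulfonyl)oxy]ethenyl}cyclohex-3-en-1-yl (2E)-2-methylbut-2-enoate
Product: 14 (1R,2R,3S,4R,6S)-2-hydroxy-1-methyl-4-{1-[(trifluoromethanesulfonyl)oxy]ethenyl}-7-oxabicyclo[4.1.0]heptan-3-yl (2E)-2-methylbut-2-enoate
Conditions: VO(acac)2 (cat.), t-BuOOH, CH2Cl2, 0 °C to rt
Reagents that add atoms: tert-butyl hydroperoxide, CC(C)(C)OO
Why: The vanadium-catalysed hydroxyl-directed epoxidation should deliver oxygen to the trisubstituted ring alkene on the face of the allylic hydroxyl, which is the face of the arm, and the electron-poor tiglate and enol triflate alkenes should not react.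

Step 11
Reactants: 14 (1R,2R,3S,4R,6S)-2-hydroxy-1-methyl-4-{1-[(trifluoromethanesulfonyl)oxy]ethenyl}-7-oxabicyclo[4.1.0]heptan-3-yl (2E)-2-methylbut-2-enoate
Product: 15 (1S,3S,4R,6S)-1-methyl-2-oxo-4-{1-[(trifluoromethanesulfonyl)oxy]ethenyl}-7-oxabicyclo[4.1.0]heptan-3-yl (2E)-2-methylbut-2-enoate
Conditions: Dess–Martin periodinane, CH2Cl2, rt
Reagents that add atoms: none
Why: Dess–Martin oxidation converts the secondary epoxy alcohol into the α,β-epoxy ketone under neutral conditions without changing a stereocentre.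

Step 12
Reactants: 16 2-methylbut-3-yn-2-ol
Product: 17 (3E)-2-methyl-4-(tributylstannyl)but-3-en-2-ol
Conditions: Bu3SnH, AIBN (cat.), toluene, 85 °C
Reagents that add atoms: tributyltin hydride, CCCC[SnH](CCCC)CCCC
Why: Radical hydrostannation of the terminal alkyne under thermodynamic control should give the (E)-β-stannyl alkene.

Step 13
Reactants: 15 (1S,3S,4R,6S)-1-methyl-2-oxo-4-{1-[(trifluoromethanesulfonyl)oxy]ethenyl}-7-oxabicyclo[4.1.0]heptan-3-yl (2E)-2-methylbut-2-enoate; 17 (3E)-2-methyl-4-(tributylstannyl)but-3-en-2-ol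
Product: 18 (1S,3S,4S,6S)-4-[(4E)-6-hydroxy-6-methyl-3-oxohepta-1,4-dien-2-yl]-1-methyl-2-oxo-7-oxabicyclo[4.1.0]heptan-3-yl (2E)-2-methylbut-2-enoate
Conditions: Pd2(dba)3 (cat.), AsPh3, CO (1 atm), NMP, 40 °C
Reagents that add atoms: carbon monoxide, [C-]#[O+]
Why: In the carbonylative Stille coupling, oxidative addition of the enol triflate, CO insertion and transfer of the alkenyl group from tin should give the cross-conjugated dienone under neutral conditions that spare the epoxy ketone, the tiglate and the free tertiary alcohol.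

Compound list
1 | but-2-yn-1-ol | CC#CCO | starting material
2 | (Z)-3-iodobut-2-en-1-ol | C/C(I)=C/CO | intermediate
3 | (Z)-1-bromo-3-iodobut-2-ene | C/C(I)=C/CBr | intermediate
4 | 2-[(4S)-2,2-dimethyl-5-oxo-1,3-dioxolan-4-yl]acetic acid | OC(=O)C[C@@H]1OC(C)(C)OC1=O | starting material
5 | 5-{2-[(4S)-2,2-dimethyl-5-oxo-1,3-dioxolan-4-yl]-1-hydroxyethylidene}-2,2-dimethyl-1,3-dioxane-4,6-dione (acyl Meldrum's acid, enol form; not isolated) | CC1(C)OC(=O)C(=C(O)C[C@@H]2OC(C)(C)OC2=O)C(=O)O1 | intermediate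
6 | prop-2-en-1-yl 4-[(4S)-2,2-dimethyl-5-oxo-1,3-dioxolan-4-yl]-3-oxobutanoate | C=CCOC(=O)CC(=O)C[C@@H]1OC(C)(C)OC1=O | intermediate
7 | 6-methyl 1-prop-2-en-1-yl (5S)-5-hydroxy-3-oxohexanedioate | C=CCOC(=O)CC(=O)C[C@H](O)C(=O)OC | intermediate
8 | 6-methyl 1-prop-2-en-1-yl (4R,5S)-5-hydroxy-4-[(2Z)-3-iodobut-2-en-1-yl]-3-oxohexanedioate (not isolated) | C=CCOC(=O)CC(=O)[C@H](C/C=C(/C)I)[C@H](O)C(=O)OC | intermediate
9 | prop-2-en-1-yl 3-[(1R,2S)-2-hydroxy-4-methyl-3-oxocyclohex-4-en-1-yl]-3-oxopropanoate | C=CCOC(=O)CC(=O)[C@@H]1CC=C(C)C(=O)[C@H]1O | intermediate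
10 | (5R,6S)-5-acetyl-6-hydroxy-2-methylcyclohex-2-en-1-one | CC(=O)[C@@H]1CC=C(C)C(=O)[C@H]1O | intermediate
11 | 1-[(1R,2S)-2-hydroxy-4-methyl-3-oxocyclohex-4-en-1-yl]ethenyl trifluoromethanesulfonate | C=C(OS(=O)(=O)C(F)(F)F)[C@@H]1CC=C(C)C(=O)[C@H]1O | intermediate
12 | (1S,6R)-3-methyl-2-oxo-6-{1-[(trifluoromethanesulfonyl)oxy]ethenyl}cyclohex-3-en-1-yl (2E)-2-methylbut-2-enoate | C=C(OS(=O)(=O)C(F)(F)F)[C@@H]1CC=C(C)C(=O)[C@H]1OC(=O)/C(C)=C/C | intermediate
13 | (1S,2S,6R)-2-hydroxy-3-methyl-6-{1-[(trifluoromethanesulfonyl)oxy]ethenyl}cyclohex-3-en-1-yl (2E)-2-methylbut-2-enoate | C=C(OS(=O)(=O)C(F)(F)F)[C@@H]1CC=C(C)[C@H](O)[C@H]1OC(=O)/C(C)=C/C | intermediate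
14 | (1R,2R,3S,4R,6S)-2-hydroxy-1-methyl-4-{1-[(trifluoromethanesulfonyl)oxy]ethenyl}-7-oxabicyclo[4.1.0]heptan-3-yl (2E)-2-methylbut-2-enoate | C=C(OS(=O)(=O)C(F)(F)F)[C@@H]1C[C@@H]2O[C@]2(C)[C@H](O)[C@H]1OC(=O)/C(C)=C/C | intermediate
15 | (1S,3S,4R,6S)-1-methyl-2-oxo-4-{1-[(trifluoromethanesulfonyl)oxy]ethenyl}-7-oxabicyclo[4.1.0]heptan-3-yl (2E)-2-methylbut-2-enoate | C=C(OS(=O)(=O)C(F)(F)F)[C@@H]1C[C@@H]2O[C@]2(C)C(=O)[C@H]1OC(=O)/C(C)=C/C | intermediate
16 | 2-methylbut-3-yn-2-ol | CC(C)(O)C#C | starting material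
17 | (3E)-2-methyl-4-(tributylstannyl)but-3-en-2-ol | CCCC[Sn](CCCC)(CCCC)/C=C/C(C)(C)O | intermediate
18 | (1S,3S,4S,6S)-4-[(4E)-6-hydroxy-6-methyl-3-oxohepta-1,4-dien-2-yl]-1-methyl-2-oxo-7-oxabicyclo[4.1.0]heptan-3-yl (2E)-2-methylbut-2-enoate | C=C(C(=O)/C=C/C(C)(C)O)[C@@H]1C[C@@H]2O[C@]2(C)C(=O)[C@H]1OC(=O)/C(C)=C/C | target

Total step count: 13. Longest linear sequence: 10 steps (3, 4, 5, 6, 7, 8, 9, 10, 11, 13).

Steps most likely to fail

Step 5. The alkenyllithium may be protonated before it reaches the ester, either by amine that is not yet re-lithiated or by intramolecular transfer from the C–H next to the keto ester enolate. The freshly alkylated carbon may also lose its configuration by re-deprotonation. Fallback: the operation is stopped after the alkylation and 8 is isolated. AlMe3 and MeNH(OMe)·HCl in CH2Cl2 convert its α-hydroxy methyl ester into the N-methoxy-N-methylamide F1, the keto ester being masked as its aluminium enolate. Excess i-PrMgCl·LiCl in THF (−20 °C to rt) then forms the magnesium alkoxide and enolate and exchanges iodine for magnesium. The far less basic alkenylmagnesium adds to the amide to give a stable chelate, which releases 9 on acidic work-up.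

Step 7. Under the strong base the β-oxido ketone may open by retro-aldol cleavage or dehydrate and aromatise, and the sulfonyl group may go to the alkoxide oxygen instead of the enolate. Fallback: 10 is first silylated (TBSOTf, 2,6-lutidine, CH2Cl2, −78 °C) to the silyl ether F2. F2 needs only one equivalent of KN(SiMe3)2 before PhNTf2 gives the silylated enol triflate F3. HF·pyridine in THF then frees the hydroxyl and gives 11.

Step 13. Transmetalation may outrun CO insertion, so that the alkenyl group couples directly, and the epoxy ketone may open at the coupling temperature. Fallback: reductive carbonylation of 15 (Pd(PPh3)4, CO, Bu3SnH, THF, 50 °C) gives the 2-substituted acrolein F4. Iododestannylation of 17 (I2, CH2Cl2, 0 °C) gives (E)-4-iodo-2-methylbut-3-en-2-ol F5. An aldehyde-selective Nozaki–Hiyama–Kishi coupling of the two (CrCl2, NiCl2 cat., DMSO, rt) gives the bis-allylic alcohol F6 as a mixture of carbinol epimers, and MnO2 in CH2Cl2 oxidises it to 18.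

Further compounds
F1 | step 5 | prop-2-en-1-yl (4R,5S)-5-hydroxy-4-[(2Z)-3-iodobut-2-en-1-yl]-6-[methoxy(methyl)amino]-3,6-dioxohexanoate | C=CCOC(=O)CC(=O)[C@H](C/C=C(/C)I)[C@H](O)C(=O)N(C)OC
F2 | step 7 | (5R,6S)-5-acetyl-6-[(tert-butyldimethylsilyl)oxy]-2-methylcyclohex-2-en-1-one | CC(=O)[C@@H]1CC=C(C)C(=O)[C@H]1O[Si](C)(C)C(C)(C)C
F3 | step 7 | 1-[(1R,2S)-2-[(tert-butyldimethylsilyl)oxy]-4-methyl-3-oxocyclohex-4-en-1-yl]ethenyl trifluoromethanesulfonate | C=C(OS(=O)(=O)C(F)(F)F)[C@@H]1CC=C(C)C(=O)[C@H]1O[Si](C)(C)C(C)(C)C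
F4 | step 13 | (1S,3S,4S,6S)-1-methyl-2-oxo-4-(3-oxoprop-1-en-2-yl)-7-oxabicyclo[4.1.0]heptan-3-yl (2E)-2-methylbut-2-enoate | C=C(C=O)[C@@H]1C[C@@H]2O[C@]2(C)C(=O)[C@H]1OC(=O)/C(C)=C/C
F5 | step 13 | (3E)-4-iodo-2-methylbut-3-en-2-ol | CC(C)(O)/C=C/I
F6 | step 13 | (1S,3S,4S,6S)-4-[(4E)-3,6-dihydroxy-6-methylhepta-1,4-dien-2-yl]-1-methyl-2-oxo-7-oxabicyclo[4.1.0]heptan-3-yl (2E)-2-methylbut-2-enoate (both carbinol epimers) | C=C(C(O)/C=C/C(C)(C)O)[C@@H]1C[C@@H]2O[C@]2(C)C(=O)[C@H]1OC(=O)/C(C)=C/C
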